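**Plan**
- Ring B carries CO2H on C1', OMe on C2', the acylated oxygen on C4' and pentyl on C6'. This is the pattern that a 1,1-dimethoxy-3-acyloxybuta-1,3-diene (C2'–C5') and an oct-2-ynoate (C1', C6') deliver, so the retrosynthesis first removes two benzyl groups and then cuts C1'–C2' and C5'–C6'.
- The dienyl ester is cut at its enol O–acyl bond into the ring-A acyl fluoride and the enolate of 4,4-dimethoxybut-3-en-2-one; the enone is cut into acetyl chloride and ketene dimethyl acetal.
- Ring A is cut at the aryl–heptyl bond (cross-coupling) and the aryl–carbonyl bond (formylation) back to 1-bromo-3,5-dimethoxybenzene.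
- Forward: ring A is bought and elaborated (heptyl, CHO, ortho-OMe to OBn, CO2H, COF), then joined to the enone as an enol ester. Ring B, the only ring made, is built last around this preformed depside ester by cycloaddition and aromatisation; hydrogenolysis finishes.
- Stereochemistry: none has to be set.

Key step: step 10

Assumption: the target has no stereocentre, axis or stereogenic double bond, so the structure as drawn is its only stereoisomer and no asymmetric step is needed; ketene dimethyl acetal is taken as purchasable.

**Route**

Step 1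
Reactants: 1 1-bromo-3,5-dimethoxybenzene; 2 heptylmagnesium bromide
Product: 3 1-heptyl-3,5-dimethoxybenzene
Conditions: NiCl2(dppp) (2 mol %), Et2O, 0 °C → reflux
Reagents that add atoms: none
Why: Nickel-catalysed Kumada–Corriu coupling of an aryl bromide with a primary alkyl Grignard reagent is reliable on electron-rich arenes, and the chelating dppp ligand should suppress β-hydride elimination of the heptyl group.

Step 2
Reactants: 3 1-heptyl-3,5-dimethoxybenzene
Product: 5 2-heptyl-4,6-dimethoxybenzaldehyde, via aryl iminium chloride 4 (not isolated)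
Conditions: POCl3, DMF, 0 → 80 °C; then H2O, 50 °C
Reagents that add atoms: N,N-dimethylformamide, CN(C)C=O; water, O
Why: Vilsmeier–Haack formylation of 5-alkylresorcinol dimethyl ethers should occur at the position ortho to one methoxy and para to the other (the two such sites are equivalent) rather than between the methoxy groups, and the iminium salt is hydrolysed on aqueous work-up.

Step 3
Reactants: 5 2-heptyl-4,6-dimethoxybenzaldehyde
Product: 7 2-heptyl-6-hydroxy-4-methoxybenzaldehyde, via aryloxydichloroborane 6 (not isolated)
Conditions: BCl3 (1.2 equiv), CH2Cl2, −78 → 0 °C; then H2O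
Reagents that add atoms: none
Why: Chelation-directed Lewis-acid ether cleavage: BCl3 bound to the formyl oxygen should cleave only the ortho methyl ether through a six-membered chelate and leave the para methoxy group intact.

Step 4
Reactants: 7 2-heptyl-6-hydroxy-4-methoxybenzaldehyde
Product: 8 2-(benzyloxy)-6-heptyl-4-methoxybenzaldehyde
Conditions: BnBr, K2CO3, DMF, 60 °C
Reagents that add atoms: benzyl bromide, BrCc1ccccc1
Why: Williamson etherification of the phenoxide; gentle heating overcomes the hydrogen bond of the salicylaldehyde hydroxyl.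

Step 5
Reactants: 8 2-(benzyloxy)-6-heptyl-4-methoxybenzaldehyde
Product: 9 2-(benzyloxy)-6-heptyl-4-methoxybenzoic acid
Conditions: NaClO2, NaH2PO4, 2-methylbut-2-ene (excess), t-BuOH/THF/H2O, 0 °C → rt
Reagents that add atoms: sodium chlorite, [Na+].[O-][Cl+][O-]
Why: Pinnick oxidation converts hindered aryl aldehydes into acids under buffered conditions, and the alkene scavenger removes hypochlorous acid before it can chlorinate the electron-rich ring.

Step 6
Reactants: 9 2-(benzyloxy)-6-heptyl-4-methoxybenzoic acid
Product: 10 2-(benzyloxy)-6-heptyl-4-methoxybenzoyl fluoride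
Conditions: cyanuric fluoride (0.4 equiv), pyridine, CH2Cl2, −10 °C → rt
Reagents that add atoms: cyanuric fluoride, Fc1nc(F)nc(F)n1
Why: Deoxyfluorination of a carboxylic acid with cyanuric fluoride gives an isolable acyl fluoride without strong acid, so the benzyl ether is not endangered.

Step 7
Reactants: 11 acetyl chloride; 12 1,1-dimethoxyethene
Product: 13 4,4-dimethoxybut-3-en-2-one
Conditions: 12 (2.1 equiv), Et2O, 0 °C → rt; distillation
Reagents that add atoms: none
Why: C-acylation of a ketene acetal by an acid chloride: the nucleophilic CH2 carbon attacks the acyl chloride and the dialkoxycarbenium ion loses a proton to give the acylketene acetal, with the second equivalent of 12 taking up the HCl.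

Step 8
Reactants: 13 4,4-dimethoxybut-3-en-2-one; 10 2-(benzyloxy)-6-heptyl-4-methoxybenzoyl fluoride
Product: 15 4,4-dimethoxybuta-1,3-dien-2-yl 2-(benzyloxy)-6-heptyl-4-methoxybenzoate, via potassium dienolate 14 (not isolated)
Conditions: KHMDS, THF, −78 °C (13 added to base); then 10, −78 → 0 °C; non-aqueous work-up, filtration through Et3N-deactivated silica
Reagents that add atoms: none
Why: Kinetic deprotonation of the acetyl CH3, the only enolisable site, followed by enolate O-acylation (enol ester formation); a dissociated potassium enolate and a hard, di-ortho-substituted aroyl fluoride should favour attack through oxygen over carbon.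

Step 9
Reactants: 16 oct-2-ynoic acid
Product: 17 benzyl oct-2-ynoate
Conditions: BnBr, K2CO3, DMF, rt
Reagents that add atoms: benzyl bromide, BrCc1ccccc1
Why: SN2 O-alkylation of the carboxylate with benzyl bromide; the mild carbonate base should not isomerise or add to the ynoate.

Step 10
Reactants: 15 4,4-dimethoxybuta-1,3-dien-2-yl 2-(benzyloxy)-6-heptyl-4-methoxybenzoate; 17 benzyl oct-2-ynoate
Product: 19 benzyl 4-{[2-(benzyloxy)-6-heptyl-4-methoxybenzoyl]oxy}-2-methoxy-6-pentylbenzoate, via cyclohexadiene cycloadduct 18 (not isolated)
Conditions: 17 (3 equiv), o-xylene (2 M), 135 °C, Ar sweep, base-washed glassware; then PPTS (cat.), CH2Cl2, rt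
Reagents that add atoms: none
Why: Proposed new method: the ketene-acetal terminus makes 15 an electron-rich diene with its largest HOMO coefficient on the unsubstituted CH2 carbon, so an asynchronous normal-demand Diels–Alder reaction with 17 should join that CH2 to the pentyl-bearing β-carbon and the acetal carbon to the ester-bearing α-carbon, giving cyclohexa-1,4-diene 18. The closest known reaction types are the Diels–Alder/aromatisation of 1,1-dialkoxy-3-silyloxybuta-1,3-dienes with acetylenic esters and cycloadditions of 2-acyloxy-1,3-dienes; because acyloxy is a weaker donor than silyloxy, heat and excess dienophile are used. Ring B is closed by the intermolecular [4+2] cycloaddition itself, both new bonds (C1'–C2' and C5'–C6') forming suprafacially in one six-membered transition state, after which 18 aromatises by 1,4-loss of methanol from the bis-allylic dimethyl ketal carbon and the ring CH2. No stereocentre is created, since the only sp3 ring carbons of 18 each carry two identical substituents and both become sp2. The selectivity needed is regiochemical (methoxy next to the carboxylate, acyloxy para to it); it is secured by the matched polarisation of the 1,1-dimethoxy diene and the ynoate β-carbon, which the 3-acyloxy group reinforces. Anhydrous, acid-free conditions until the diene is consumed, with methanol swept out, should keep the ketene acetal and the enol ester intact.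

Step 11
Reactants: 19 benzyl 4-{[2-(benzyloxy)-6-heptyl-4-methoxybenzoyl]oxy}-2-methoxy-6-pentylbenzoate
Product: 20 4-[(2-heptyl-6-hydroxy-4-methoxybenzoyl)oxy]-2-methoxy-6-pentylbenzoic acid
Conditions: H2 (1 atm), 10% Pd/C, EtOAc, rt
Reagents that add atoms: none
Why: Catalytic hydrogenolysis cleaves the benzyl ether and the benzyl ester together, while the aryl ester link, the methyl ethers and both arenes are inert under these conditions.

**Compound list**
1 | 1-bromo-3,5-dimethoxybenzene | COc1cc(Br)cc(OC)c1 | starting material
2 | heptylmagnesium bromide | CCCCCCC[Mg]Br | starting material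
3 | 1-heptyl-3,5-dimethoxybenzene | CCCCCCCc1cc(OC)cc(OC)c1 | intermediate
4 | N-[(2-heptyl-4,6-dimethoxyphenyl)methylidene]-N-methylmethanaminium chloride | CCCCCCCc1cc(OC)cc(OC)c1C=[N+](C)C.[Cl-] | intermediate
5 | 2-heptyl-4,6-dimethoxybenzaldehyde | CCCCCCCc1cc(OC)cc(OC)c1C=O | intermediate
6 | dichloro(2-formyl-3-heptyl-5-methoxyphenoxy)borane | CCCCCCCc1cc(OC)cc(OB(Cl)Cl)c1C=O | intermediate
7 | 2-heptyl-6-hydroxy-4-methoxybenzaldehyde | CCCCCCCc1cc(OC)cc(O)c1C=O | intermediate
8 | 2-(benzyloxy)-6-heptyl-4-methoxybenzaldehyde | CCCCCCCc1cc(OC)cc(OCc2ccccc2)c1C=O | intermediate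
9 | 2-(benzyloxy)-6-heptyl-4-methoxybenzoic acid | CCCCCCCc1cc(OC)cc(OCc2ccccc2)c1C(=O)O | intermediate
10 | 2-(benzyloxy)-6-heptyl-4-methoxybenzoyl fluoride | CCCCCCCc1cc(OC)cc(OCc2ccccc2)c1C(F)=O | intermediate
11 | acetyl chloride | CC(=O)Cl | starting material
12 | 1,1-dimethoxyethene | C=C(OC)OC | starting material
13 | 4,4-dimethoxybut-3-en-2-one | CC(=O)C=C(OC)OC | intermediate
14 | potassium 4,4-dimethoxybuta-1,3-dien-2-olate | C=C([O-])C=C(OC)OC.[K+] | intermediate
15 | 4,4-dimethoxybuta-1,3-dien-2-yl 2-(benzyloxy)-6-heptyl-4-methoxybenzoate | CCCCCCCc1cc(OC)cc(OCc2ccccc2)c1C(=O)OC(=C)C=C(OC)OC | intermediate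
16 | oct-2-ynoic acid | CCCCCC#CC(=O)O | starting material
17 | benzyl oct-2-ynoate | CCCCCC#CC(=O)OCc1ccccc1 | intermediate
18 | benzyl 4-{[2-(benzyloxy)-6-heptyl-4-methoxybenzoyl]oxy}-6,6-dimethoxy-2-pentylcyclohexa-1,4-diene-1-carboxylate | CCCCCCCc1cc(OC)cc(OCc2ccccc2)c1C(=O)OC1=CC(OC)(OC)C(C(=O)OCc2ccccc2)=C(CCCCC)C1 | intermediate
19 | benzyl 4-{[2-(benzyloxy)-6-heptyl-4-methoxybenzoyl]oxy}-2-methoxy-6-pentylbenzoate | CCCCCCCc1cc(OC)cc(OCc2ccccc2)c1C(=O)Oc1cc(CCCCC)c(C(=O)OCc2ccccc2)c(OC)c1 | intermediate
20 | 4-[(2-heptyl-6-hydroxy-4-methoxybenzoyl)oxy]-2-methoxy-6-pentylbenzoic acid | CCCCCCCc1cc(OC)cc(O)c1C(=O)Oc1cc(CCCCC)c(C(=O)O)c(OC)c1 | target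

**Count**
Total steps: 11. Longest linear sequence: 9 (steps 1–6, 8, 10, 11).

**Steps most likely to fail**

Step 10. The cycloaddition with the β-alkyl ynoate may be slower than thermal decomposition of the dienyl ester, through methanol adding to the ketene acetal or cleaving the enol ester, and aromatisation may stall. The fallback builds ring B by the established silyloxydiene version of the same cycloaddition and forms the depside ester afterwards. It sets out from enone 13, which is O-silylated (TBSOTf, Et3N, Et2O, 0 °C) to 3-(tert-butyldimethylsilyloxy)-1,1-dimethoxybuta-1,3-diene F1. Heating F1 with ynoate 17 should give the cycloadduct benzyl 4-(tert-butyldimethylsilyloxy)-6,6-dimethoxy-2-pentylcyclohexa-1,4-diene-1-carboxylate F2, which loses methanol to benzyl 4-(tert-butyldimethylsilyloxy)-2-methoxy-6-pentylbenzoate F3. TBAF then frees benzyl 4-hydroxy-2-methoxy-6-pentylbenzoate F4, whose sodium phenoxide (NaH, THF) is acylated with acyl fluoride 10. The fallback rejoins the route at 19.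

Step 8. The ambident enolate may be acylated on carbon, 13 may self-condense under the strong base, or the ketene acetal may hydrolyse during isolation. The fallback replaces the metal enolate by a neutral silyl enol ether. From enone 13, silylation (TMSCl, Et3N, cat. ZnCl2) gives 1,1-dimethoxy-3-(trimethylsilyloxy)buta-1,3-diene F5. Fluoride-catalysed acyl transfer from acyl fluoride 10 (cat. TBAT or KF/18-crown-6, THF) then delivers the enol ester with loss of fluorotrimethylsilane. The fallback rejoins the route at 15.

Step 7. The dimethoxycarbenium intermediate may lose chloromethane instead of a proton, giving methyl acetoacetate, or the ketene acetal may polymerise under the HCl formed. The fallback starts from acetyl chloride 11 and avoids the ketene acetal. Friedel–Crafts acylation of 1,1-dichloroethene (AlCl3, CH2Cl2) gives 4,4,4-trichlorobutan-2-one F6, which loses HCl on distillation to 4,4-dichlorobut-3-en-2-one F7. Double addition–elimination with NaOMe in MeOH then replaces both chlorides. The fallback rejoins the route at 13.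

**Further compounds**
F1 | step 10 | 3-(tert-butyldimethylsilyloxy)-1,1-dimethoxybuta-1,3-diene | C=C(O[Si](C)(C)C(C)(C)C)C=C(OC)OC
F2 | step 10 | benzyl 4-(tert-butyldimethylsilyloxy)-6,6-dimethoxy-2-pentylcyclohexa-1,4-diene-1-carboxylate | CCCCCC1=C(C(=O)OCc2ccccc2)C(OC)(OC)C=C(O[Si](C)(C)C(C)(C)C)C1
F3 | step 10 | benzyl 4-(tert-butyldimethylsilyloxy)-2-methoxy-6-pentylbenzoate | CCCCCc1cc(O[Si](C)(C)C(C)(C)C)cc(OC)c1C(=O)OCc1ccccc1
F4 | step 10 | benzyl 4-hydroxy-2-methoxy-6-pentylbenzoate | CCCCCc1cc(O)cc(OC)c1C(=O)OCc1ccccc1
F5 | step 8 | 1,1-dimethoxy-3-(trimethylsilyloxy)buta-1,3-diene | C=C(O[Si](C)(C)C)C=C(OC)OC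
F6 | step 7 | 4,4,4-trichlorobutan-2-one | CC(=O)CC(Cl)(Cl)Cl
F7 | step 7 | 4,4-dichlorobut-3-en-2-one | CC(=O)C=C(Cl)Cl
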